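The data are calculated for an exercise, noise included.

The north run was where I started, since its late readings had stopped moving.

| flask | starting material | partner | remark | time |
|---|---|---|---|---|
| north-west | 0.48 M | 0.80 M | run made earlier |  |
| north | 2 M | 0.80 M | run made earlier |  |
| green | 0.40 M | 0.800 M |  | 40 h |
| red | 0.80 M | 0.800 M |  | 40 h |
| teal | 1.5 M | 0.800 M |  | 40 h |

- north-west (time / h: target / %, starting material / %): 3.00: 5.8, 94.6; 8.00: 12.0, 88.0; 15.0: 17.3, 83.3; 40.0: 27.4, 73.4
- north (time / h: target / %, starting material / %): 5.00: 13.8, 86.1; 15.0: 20.9, 78.0; 25.0: 22.0, 78.5; 40.0: 21.3, 78.9

(scatter of a reading: 0.5 percentage points)

- the numbers in the tables scatter with a standard deviation of 0.5 percentage points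
- "hardly changes" means that all values lie within two and a half points (for a concentration: within two and a half percent of the largest)

- amount of target at the end, in percent of the starting material charged for green, red, teal, in this order
- the course of these numbers from the first flask to the last (hardly changes / rises all the way / rises, then falls / falls, then rises / falls all the way)

In north, target and starting material summed to 100% of the charge at the last reading, so I reckoned with fractions of the charge and took the fraction of starting material left as one minus the target fraction. North levelled at a mean of 21.4% over its late readings, and my first estimate was that fraction as a fixed ceiling. The objection stood in the other table: north-west had reached 27.4%, more than north's level, and was still rising.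

So I looked for a number that stays put while the ceiling moves. Partner was charged at 0.80 M in both runs and at 0.800 M in the new flasks. Let y be the target fraction and r the charge of starting material over the charge of partner. If each target takes one partner, the fraction of partner not in target is one minus r·y. North then gave 0.586 for the stopping number, the target fraction divided by the fraction of starting material left and by the fraction of partner not in target. Holding it fixed, I solved for y in each flask:

green 32.9%, red 29.3%, teal 24.2%, north-west 32.1%

But a ceiling is not the value at 40 h. North-west's last reading lay below the ceiling I had reckoned for it, with 14.6% of the way still left by that reckoning. I assumed that this fraction decays exponentially in time multiplied by the charge of starting material. For north's first reading that predicted 36.8% of the way left, and the reading gave 35.5%. My row at 40 h was therefore: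

green 26.2%, red 28.1%, teal 24.2%

Red stood highest in my estimate.

The forecast, close to mine but not the same, gave 25.5%, 28%, 24.5%, with the course rises, then falls, on the ground that “the ceiling depends on concentration”.

The flasks gave 25.9%, 28.7%, 24.2%, with the course rises, then falls.

    2 partner → self-condensation product (k = 0.200 M⁻¹ h⁻¹)
    starting material + partner → target, rate k2*[starting material]^1.5*[partner]^0.5 (k = 0.0370 M⁻¹ h⁻¹)

In teal at 40.0 h, partner, the limiting reagent, stood at 0%, and the self-condensation product held 54.7% of the partner charge, against 54.7% not in target. The stopping number counts that fraction without asking where it went, and teal's end gives 0.584 against 0.586. Green, after 400 h, held 32.8% target with partner at 0%, and its ceiling from the stopping number was 32.9%.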